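**Retrosynthetic overview**

- Feature: in the chroman-2-one, arene carbons C5–C6–C7 (two phenolic carbons flanking the prenyl-bearing C6) are a prenylmalonyl C3 unit. C8–C8a–C4a are the α-carbon, carbonyl carbon and α′-carbon of a ketone whose oxygen is O1, already acylated as the lactone, and C8 also carries the benzoyl group.
- Key disconnection: C7–C8 and C4a–C5, which gives a 6-phenacyl-4-phenyl-3,4-dihydropyran-2-one and prenylmalonyl dichloride ([3+3] double C-acylation, then enolisation to the benzene ring).
- Enol lactone: the O1–C8a enol-ester bond comes from a 5,7-dioxo-3,7-diphenylheptanoic acid. Its diketone comes from C-acylation of acetophenone by monomethyl 3-phenylglutarate, made by desymmetrising methanolysis of the meso anhydride, which sets C4.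
- Dichloride: malonic ester alkylation with prenyl bromide, saponification, HCl-free chlorination.
- Ring order: the dihydropyranone (lactone) ring first, the benzene ring last.

Key step: step 8

Remark (assumption): the quinine-derived thiourea is taken to give the R hemiester 2; if the sense of induction is opposite, the quinidine-derived pseudoenantiomer is used, checked by optical rotation of 2.
Remark (assumption): enol lactone 8 is drawn as its endocyclic 5,6-ene tautomer; the conjugated exocyclic tautomer 7 may persist, and both give the same dienolate on deprotonation, so step 8 does not depend on the tautomer ratio.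
Remark: the descriptor at the benzylic carbon changes along the route (R in 2, S in 8, R in 16) only because CIP priorities change; the spatial arrangement set in step 1 is never altered.

**Route**

Step 1
Reactants: 1 3-phenylglutaric anhydride
Product: 2 (R)-5-methoxy-5-oxo-3-phenylpentanoic acid
Conditions: MeOH (10 equiv), 1-[3,5-bis(trifluoromethyl)phenyl]-3-(9-deoxy-epi-quinin-9-yl)thiourea (10 mol%), MTBE, rt
Reagents that add atoms: methanol, CO
Why: Cinchona-catalysed enantioselective alcoholysis (desymmetrisation) of a meso 3-arylglutaric anhydride, in which the thiourea activates one enantiotopic carbonyl and the quinuclidine delivers methanol, should set the benzylic stereocentre (the later C4) as R; crystallisation of an amine salt can raise the enantiopurity if needed.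

Step 2
Reactants: 2 (R)-5-methoxy-5-oxo-3-phenylpentanoic acid; 3 acetophenone
Product: 5 methyl (R)-5,7-dioxo-3,7-diphenylheptanoate, via acid chloride 4 (not isolated)
Conditions: (COCl)2, DMF (cat.), CH2Cl2, 0 °C to rt, concentrate; then 3 (1.5 equiv), MgBr2·OEt2 (2.5 equiv), i-Pr2NEt (3 equiv), CH2Cl2, 0 °C to rt
Reagents that add atoms: none
Why: Claisen-type C-acylation of a ketone by an acid chloride under soft enolisation should give the 1,3-diketone as its magnesium chelate, which resists a second acylation; the methyl ester is inert, the stereocentre is not α to a carbonyl, and keeping 4 cold avoids symmetrisation through the cyclic anhydride.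

Step 3
Reactants: 5 methyl (R)-5,7-dioxo-3,7-diphenylheptanoate
Product: 6 (R)-5,7-dioxo-3,7-diphenylheptanoic acid
Conditions: LiOH·H2O (3 equiv), THF/H2O 3:1, 0 °C to rt; then 1 M HCl to pH 2–3, 0 °C
Reagents that add atoms: lithium hydroxide, [Li+].[OH-]
Why: Saponification of the methyl ester, during which the β-diketone sits as its enolate and is shielded from retro-Claisen cleavage, should return the diketo acid on cold acidification.

Step 4
Reactants: 6 (R)-5,7-dioxo-3,7-diphenylheptanoic acid
Product: 8 (S)-6-(2-oxo-2-phenylethyl)-4-phenyl-3,4-dihydro-2H-pyran-2-one, via exocyclic phenacylidene lactone 7 (not isolated)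
Conditions: N,N′-diisopropylcarbodiimide (1.1 equiv), CH2Cl2, 0 °C to rt; filtration, short silica column
Reagents that add atoms: none
Why: Enol lactonisation of a δ-keto acid, in which the O-acylisourea is attacked by the enol oxygen of the strongly enolised β-diketone (6-exo-trig at the acyl carbon), should give 7 and, by tautomerisation, 8; no DMAP or other acyl-transfer catalyst is present, so O-to-C acyl migration to the cyclic triketone is not promoted.

Step 5
Reactants: 9 diethyl malonate; 10 prenyl bromide
Product: 11 diethyl 2-(3-methylbut-2-en-1-yl)malonate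
Conditions: NaH (1.0 equiv), 9 (1.5 equiv), THF, 0 °C; then 10 (1.0 equiv), 0 °C to rt
Reagents that add atoms: none
Why: Malonic ester alkylation (SN2 of the sodium enolate on a primary allylic bromide), with excess malonate to limit dialkylation.

Step 6
Reactants: 11 diethyl 2-(3-methylbut-2-en-1-yl)malonate
Product: 12 2-(3-methylbut-2-en-1-yl)malonic acid
Conditions: KOH (2.5 equiv), EtOH/H2O, rt; then cold 1 M HCl to pH 2, extraction without heating
Reagents that add atoms: potassium hydroxide, [K+].[OH-]
Why: Saponification of both esters at room temperature, with brief cold acidification so that neither decarboxylation nor acid-induced lactonisation onto the trisubstituted alkene sets in.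

Step 7
Reactants: 12 2-(3-methylbut-2-en-1-yl)malonic acid
Product: 13 prenylmalonyl dichloride [2-(3-methylbut-2-en-1-yl)malonyl dichloride]
Conditions: 1-chloro-N,N,2-trimethylprop-1-en-1-amine (2.2 equiv), CH2Cl2, 0 °C to rt; used at once as the solution
Reagents that add atoms: 1-chloro-N,N,2-trimethylprop-1-en-1-amine (Ghosez reagent), CC(C)=C(Cl)N(C)C
Why: Acid chloride formation with an α-chloroenamine is neutral and releases no HCl, so the prenyl double bond should survive; the only by-product is an inert tertiary amide.

Step 8
Reactants: 8 (S)-6-(2-oxo-2-phenylethyl)-4-phenyl-3,4-dihydro-2H-pyran-2-one; 13 prenylmalonyl dichloride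
Product: 16 (R)-8-benzoyl-5,7-dihydroxy-6-(3-methylbut-2-en-1-yl)-4-phenylchroman-2-one, via C8-acylated keto acid chloride 14 (not isolated), via cyclohexenetrione tautomer 15 (not isolated)
Conditions: 8, MgBr2·OEt2 (3 equiv), i-Pr2NEt (4.5 equiv), CH2Cl2, −20 °C; 13 (1.05 equiv) added over 1 h; then rt to 40 °C; cold aqueous citric acid work-up
Reagents that add atoms: none
Why: Proposed new method: under soft enolisation the magnesium dienolate of 8 should be C-acylated at the phenacyl carbon (the future C8) by 13 or the chlorocarbonyl ketene derived from it to give 14; deprotonation of the now doubly activated C8–H gives a magnesium β-diketonate conjugated with the C8a=C4a enol-ester double bond, and C4a then attacks the remaining acyl chloride (or, after loss of HCl, the acylketene, which amounts to a 6π-electrocyclisation of a dienylketene) to give 15, which enolises twice to the benzene ring. The closest known reactions are the α,α′-double C-acylation of enol ethers by malonyl dichloride (Effenberger cyclisation), the Claisen cyclisation of 3,5,7-triketo esters to acylphloroglucinols and the MgBr2-mediated C-acylation of ketones by acid chlorides; none has been shown with an enol lactone as the dinucleophile. The carbocycle closes in a 6-exo-trig mode at the acyl carbon (C4a onto C5). No stereocentre is formed, and C4, which is neither enolisable nor part of the reacting π-system, should be carried through unchanged. The selectivity needed is C- over O-acylation in the ring closure: O1 is blocked as the lactone, and chelation of divalent magnesium between the benzoyl and C7 oxygens should turn the benzoyl oxygen away from the acyl chloride (which would otherwise close a 4-hydroxy-2-pyranone) and hold the chlorocarbonyl arm next to C4a. Because the lactone is never opened, the regiochemistry (lactone oxygen next to the benzoyl-bearing C8, free hydroxyl at C5) is fixed by connectivity.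

**Compound list**

1 | 3-phenylglutaric anhydride | O=C1CC(c2ccccc2)CC(=O)O1 | starting material
2 | (R)-5-methoxy-5-oxo-3-phenylpentanoic acid | OC(=O)C[C@@H](c1ccccc1)CC(=O)OC | intermediate
3 | acetophenone | CC(=O)c1ccccc1 | starting material
4 | methyl (S)-5-chloro-5-oxo-3-phenylpentanoate | ClC(=O)C[C@@H](c1ccccc1)CC(=O)OC | intermediate
5 | methyl (R)-5,7-dioxo-3,7-diphenylheptanoate | O=C(CC(=O)C[C@@H](c1ccccc1)CC(=O)OC)c1ccccc1 | intermediate
6 | (R)-5,7-dioxo-3,7-diphenylheptanoic acid | O=C(CC(=O)C[C@@H](c1ccccc1)CC(=O)O)c1ccccc1 | intermediate
7 | (R,Z)-6-(2-oxo-2-phenylethylidene)-4-phenyltetrahydro-2H-pyran-2-one | O=C(c1ccccc1)/C=C1\OC(=O)C[C@H](c2ccccc2)C1 | intermediate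
8 | (S)-6-(2-oxo-2-phenylethyl)-4-phenyl-3,4-dihydro-2H-pyran-2-one | O=C(CC1=C[C@@H](c2ccccc2)CC(=O)O1)c1ccccc1 | intermediate
9 | diethyl malonate | CCOC(=O)CC(=O)OCC | starting material
10 | prenyl bromide (1-bromo-3-methylbut-2-ene) | CC(C)=CCBr | starting material
11 | diethyl 2-(3-methylbut-2-en-1-yl)malonate | CCOC(=O)C(CC=C(C)C)C(=O)OCC | intermediate
12 | 2-(3-methylbut-2-en-1-yl)malonic acid | OC(=O)C(CC=C(C)C)C(=O)O | intermediate
13 | prenylmalonyl dichloride | O=C(Cl)C(CC=C(C)C)C(=O)Cl | intermediate
14 | 2-(3-methylbut-2-en-1-yl)-3,5-dioxo-4-[(4S)-2-oxo-4-phenyl-3,4-dihydro-2H-pyran-6-yl]-5-phenylpentanoyl chloride (labile centres undefined) | O=C(Cl)C(CC=C(C)C)C(=O)C(C(=O)c1ccccc1)C1=C[C@@H](c2ccccc2)CC(=O)O1 | intermediate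
15 | (4S)-8-benzoyl-6-(3-methylbut-2-en-1-yl)-4-phenyl-3,4-dihydro-2H-chromene-2,5,7(4aH,6H)-trione, the non-aromatic triketone tautomer of 16 (C4a and C6 undefined) | CC(C)=CCC1C(=O)C(C(=O)c2ccccc2)=C2OC(=O)C[C@H](c3ccccc3)C2C1=O | intermediate
16 | (R)-8-benzoyl-5,7-dihydroxy-6-(3-methylbut-2-en-1-yl)-4-phenylchroman-2-one | CC(C)=CCc1c(O)c(C(=O)c2ccccc2)c2c(c1O)[C@@H](c1ccccc1)CC(=O)O2 | target

**Step count**

Total: 8 steps (steps 1–4 to the enol lactone, steps 5–7 to the dichloride, step 8 joining them).
Longest linear sequence: 5 steps (1 → 2 → 5 → 6 → 8 → 16).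

**Steps most likely to fail**

1. Step 8 (the proposed new method). The second acyl group may close through the benzoyl enolate oxygen to a 4-hydroxy-2-pyranone instead of through C4a, or the chlorocarbonyl ketene may oligomerise before it is captured. The fallback uses known reaction types, builds the arene first, sets out from prenyl bromide 10 and comes back to the route at 16. Purchased 5,7-dimethoxycoumarin undergoes asymmetric 1,4-addition of phenylboronic acid (Rh(acac)(C2H4)2, (R)-Segphos, taken to be the ligand enantiomer that gives the R product, dioxane/H2O, 60 °C) to give (R)-5,7-dimethoxy-4-phenylchroman-2-one F1. Friedel–Crafts benzoylation (PhCOCl, AlCl3, CH2Cl2, 0 °C) is expected at C8, para to the 5-methoxy group, as in acylations of 5,7-dioxygenated 4-substituted coumarins, and gives (R)-8-benzoyl-5,7-dimethoxy-4-phenylchroman-2-one F2; any C6 isomer is removed by chromatography. BBr3 (CH2Cl2, −78 °C to rt) cleaves both methyl ethers to (R)-8-benzoyl-5,7-dihydroxy-4-phenylchroman-2-one F3. C-Prenylation of F3 at C6, the only free ring carbon, with 10 (DBU, THF, 0 °C, anhydrous so that the lactone stays closed) gives 16.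

2. Step 4. Carboxyl activation may lead to C-acylation of the diketone (cyclic triketone) or to N-acylurea formation, and the vinylogous anhydride may ring-open on isolation. The fallback carries the acyl donor as a thioester from the start, so that steps 3 and 4 are replaced; it sets out from anhydride 1 and comes back at 8. Thiolysis of 1 with phenylmethanethiol under the same cinchona thiourea catalyst gives (R)-5-(benzylsulfanyl)-5-oxo-3-phenylpentanoic acid F4. Oxalyl chloride with catalytic DMF (CH2Cl2, 0 °C) gives S-benzyl (S)-5-chloro-5-oxo-3-phenylpentanethioate F5. Addition of F5 to the lithium enolate of acetophenone 3 (LiN(SiMe3)2, THF, −78 °C) gives S-benzyl (R)-5,7-dioxo-3,7-diphenylheptanethioate F6. Thiophile-triggered acyl transfer to the diketone enol oxygen (AgOCOCF3, Na2HPO4, CH2Cl2, rt) then closes the enol lactone 8 without a free acid or a carbodiimide.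

3. Step 7. The diacid or dichloride may lose material through addition of adventitious HCl to the prenyl double bond, lactonisation onto it, or dehydrochlorination to the ketene and its oligomerisation on standing. The fallback avoids the free acid at the chlorination stage; it sets out from diacid 12 and comes back at 13. Silylation of 12 with HN(SiMe3)2 (CH2Cl2, rt) gives bis(trimethylsilyl) 2-(3-methylbut-2-en-1-yl)malonate F7, which with oxalyl chloride and catalytic DMF (CH2Cl2, 0 °C) should give 13 with only volatile, non-acidic by-products; the solution is used at once in step 8.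

**Further compounds**

F1 | step 8 | (R)-5,7-dimethoxy-4-phenylchroman-2-one | COc1cc(OC)c2c(c1)OC(=O)C[C@@H]2c1ccccc1
F2 | step 8 | (R)-8-benzoyl-5,7-dimethoxy-4-phenylchroman-2-one | COc1cc(OC)c2c(c1C(=O)c1ccccc1)OC(=O)C[C@@H]2c1ccccc1
F3 | step 8 | (R)-8-benzoyl-5,7-dihydroxy-4-phenylchroman-2-one | Oc1cc(O)c2c(c1C(=O)c1ccccc1)OC(=O)C[C@@H]2c1ccccc1
F4 | step 4 | (R)-5-(benzylsulfanyl)-5-oxo-3-phenylpentanoic acid | OC(=O)C[C@@H](c1ccccc1)CC(=O)SCc1ccccc1
F5 | step 4 | S-benzyl (S)-5-chloro-5-oxo-3-phenylpentanethioate | ClC(=O)C[C@@H](c1ccccc1)CC(=O)SCc1ccccc1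
F6 | step 4 | S-benzyl (R)-5,7-dioxo-3,7-diphenylheptanethioate | O=C(CC(=O)C[C@@H](c1ccccc1)CC(=O)SCc1ccccc1)c1ccccc1
F7 | step 7 | bis(trimethylsilyl) 2-(3-methylbut-2-en-1-yl)malonate | C[Si](C)(C)OC(=O)C(CC=C(C)C)C(=O)O[Si](C)(C)C
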